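**Assumption (chemistry):** (9Z)-octadec-9-enedioic acid (7) is taken to be purchasable as the geometrically pure cis diacid (the ω-oxidation product of oleic acid). The cis geometry is therefore bought, not made.

## The problem

Oncostemonol B (20) consists of two 5-alkylresorcinol rings, ring A (bearing the single acetate) and ring B, joined through C1 and C16 of an unbranched (8Z)-hexadec-8-ene chain. It has no stereogenic centre. The only stereochemical element is the cis double bond at the midpoint of the chain, seven methylene groups from either ring, so nothing in the molecule can direct its formation. It is best brought in intact and kept away from whatever isomerises or saturates an isolated alkene (radical chains, halogens, hydrogenation catalysts, metal hydrides, hot strong acid). Between alkene and arenes the chain is bare, so each ring–chain junction must come either from an sp2–sp3 coupling at a finished arene or from growing the ring on a chain terminus. The aryl acetate does not survive hydroxide, alkoxide, hydride or organometallic reagents and has to go on last, and the free resorcinols are readily oxidised as phenoxides in air. Apart from the acetyl group the molecule is symmetric, which invites a two-directional synthesis but leaves a final desymmetrisation of four equivalent phenols. The key step rests on the 1,3,5 pattern of each ring: the chain-bearing carbon and the two oxygen-bearing carbons are mutually meta, with a CH between each pair. Four contiguous ring carbons with both oxygens map onto a 1,1-dialkoxy-3-silyloxybuta-1,3-diene, and the other two (the chain-bearing carbon and one CH neighbour) onto an alkyne whose second carbon carries an ester that activates, directs and is later lost.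

## Retrosynthesis

**20 ⇒ 19.** The acetyl C–O bond of ring A is cut first, because the acetate is the one group that tolerates none of the basic or nucleophilic chemistry needed elsewhere. The precursor, tetraphenol 19, has two identical rings and four equivalent hydroxyl groups, so everything before it can be done at both chain ends at once. The forward step is a mono-acylation of four equivalent sites, which is statistical for any route through a symmetric intermediate. It is therefore planned at partial conversion with recovery of 19. Differentiating the rings earlier would need two unlike chain ends from the start and roughly double the work.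

**19 ⇒ 17 ⇒ 16.** In each ring a methoxycarbonyl group is put back on the CH between the chain-bearing carbon and one oxygen-bearing carbon (giving 17), and the oxygen next to that ester is capped as a methyl ether (giving 16). The ester is what a ring-forming cycloaddition needs as activator and regiochemical director. In 17 it sits ortho and para to hydroxyl groups, where hydrolysis is followed by easy protodecarboxylation. The methyl ether lies ortho to the ester, where chelation-controlled Lewis-acid cleavage removes it without touching anything else. The forward sequence must leave the alkene alone, which rules out the harsh protic or halogen-based ether cleavages.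

**16 ⇒ 13 + 6 (key disconnection).** In each ring two bonds are cut: the bond from the chain-bearing carbon to its CH neighbour, and the bond from the ester-bearing carbon to the methoxy-bearing carbon. This removes both rings and four C–C bonds in one operation and leaves the acyclic C22 bis(alk-2-ynoate) 13 and two molecules of diene 6. Against the neighbouring cut at the aryl–chain bond, this one needs no metal and no radical near the alkene. Against an intraring aldol cut of a polyketide chain, it has only one possible regiochemical outcome. The forward reaction must join the CH2 terminus of 6 to the chain-bearing alkyne carbon, aromatise by expelling one of the two methoxy groups, and ignore the isolated alkene.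

**13 ⇒ 11 ⇒ 9 ⇒ 8 ⇒ 7.** The two C(sp)–CO2Me bonds of 13 are cut to the terminal diyne 11, whose acetylide carbons are acylated in the forward sense. Each terminal alkyne carbon of 11 is then removed as a one-carbon homologation unit supplied by diazophosphonate 10, leading to dialdehyde 9. Adjusting the oxidation level through diol 8 reaches diacid 7. The eighteen carbons of 7 become the sixteen chain carbons plus the two chain-bearing ring carbons, and 7 already contains the cis alkene. This line is preferred to assembling the chain by a cis-selective olefination, because no step has to create the double-bond geometry.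

**6 ⇒ 5 ⇒ 4 ⇒ 1 + 2.** The O–Si bond of 6 is cut to the vinylogous ester 5, the two C–OMe bonds of 5 to the dichlorovinyl ketone 4, and the acyl–vinyl bond of 4 to acetyl chloride 1 and 1,1-dichloroethene 2. All three forward steps are simple polar reactions of small, distillable compounds.

## Roads not taken

**Alternative 1:** Cut the two aryl–CH2 bonds.
- Forward: diacid 7 is converted into its bis(N-hydroxyphthalimide) ester A1. This is coupled at both ends with the arylzinc reagent A2 under NiCl2(MeOCH2CH2OMe) and 4,4'-di-tert-butyl-2,2'-bipyridine, with twofold decarboxylation, to give the tetrakis(silyl ether) A3. Desilylation gives 19.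
- Merits: about four operations from 7 to 20, no ring construction, and the whole chain of 7 is used as bought.
- Weak points: the coupling runs through primary alkyl radicals and low-valent nickel. Each end can instead be reduced, dimerised or β-eliminated, and the mono-coupled and hydro-decarboxylated by-products are hydrocarbon-like silyl ethers very close in polarity to A3. Nickel hydride formed on the way can isomerise or shift the cis alkene. A2 is needed in several-fold excess and itself takes protection and metalation of a halo-resorcinol.
- Comparison: on step count this road is clearly better than the chosen plan (eleven steps, eight in the longest line). The chosen plan sets against it closed-shell thermal ring formation in which no radical or metal hydride meets the alkene, polar intermediates in which a half-reacted molecule is easily separated, and ring carbons drawn from cheap C2 and C4 building blocks. The final statistical acetylation is common to both.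

**Alternative 2:** Cut, in each ring, the bond between an oxygen-bearing carbon and the carbon lying between the two oxygen-bearing carbons, at the cyclohexane-1,3-dione oxidation level.
- Forward: dialdehyde 9 is olefinated with a stabilised acetonyl phosphorus ylide to the bis(enone) A4. Conjugate addition of a malonate ester and dealkoxycarbonylation give the bis(δ-keto ester) A5. NaOMe closes both rings by intramolecular Claisen condensation (methyl-ketone enolate onto ester) to the bis(dione) A6, which must then be dehydrogenated to 19.
- Merits: inexpensive base-mediated chemistry, an unambiguous ring closure, no moisture-sensitive diene and no sealed-tube step. The count from 9 to 19 is about five operations, the same as in the chosen plan, which also needs three steps for the diene, so this road is slightly shorter overall.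
- Weak points: A6 is two oxidation levels below the arene. Every standard aromatisation of a cyclohexane-1,3-dione (halogenation–dehydrohalogenation, palladium on carbon at high temperature, Hg(OAc)2) threatens the cis alkene with halogen addition, geometric isomerisation or hydrogen transfer, and it has to succeed twice.
- Comparison: the chosen plan reaches the aromatic oxidation level directly, because the alkyne supplies the missing unsaturation, so no oxidant is ever used in the presence of the alkene.

**Alternative 3:** Cut the ring bond between the ester-bearing carbon and the chain-bearing carbon and unfold each ring into a polyketide chain.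
- Forward: a bis(acyl donor) made from 7 is condensed with two equivalents of the trianion of methyl 3,5-dioxohexanoate A7 to give the bis(3,5,7-trioxo ester) A8. Mild base closes C2 onto the C7 ketone at each end and dehydration gives the bis(resorcylate) A9, which is identical with 17.
- Merits: biomimetic, about three operations from 7 to 17, and the phenols arrive free, so no ether cleavage is needed. In length, and in avoiding the demethylation step, this road is better than the chosen one.
- Weak points: a 3,5,7-trioxo ester has three competing closures (the wanted aldol, a Claisen closure to an acylphloroglucinol, and lactonisation to a 4-hydroxypyranone), and both ends must choose the same one. The twofold acylation of a trianion generates a product more acidic than the reagent, so proton transfer stalls the second acylation. A8 is a hexacarbonyl compound that exists as a tautomeric mixture and is hard to purify.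
- Comparison: the chosen plan sets against the shorter sequence a single regiochemical outcome fixed by orbital polarisation, neutral conditions, and stable, characterisable intermediates throughout.

Key step: step 8

## Route

Step 1
Reactants: 1 acetyl chloride; 2 1,1-dichloroethene
Product: 4 4,4-dichlorobut-3-en-2-one, via 4,4,4-trichlorobutan-2-one 3 (not isolated)
Conditions: AlCl3, CH2Cl2, 0 °C to rt; ice/aq. HCl; distillation (loss of HCl)
Reagents that add atoms: none
Why: Friedel–Crafts-type acylation of the CH2 terminus of the alkene with chloride capture gives 3, which undergoes β-elimination of HCl to the conjugated dichlorovinyl ketone; this is the established preparation of this ketone.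

Step 2
Reactants: 4 4,4-dichlorobut-3-en-2-one
Product: 5 4,4-dimethoxybut-3-en-2-one
Conditions: NaOMe (2.1 equiv), MeOH, 0 °C to rt
Reagents that add atoms: sodium methoxide, [Na+].[O-]C
Why: Twofold nucleophilic vinylic substitution (addition–elimination through the enolate) at the β-carbon of the enone replaces both chlorides and gives the vinylogous ester.

Step 3
Reactants: 5 4,4-dimethoxybut-3-en-2-one
Product: 6 1,1-dimethoxy-3-(trimethylsilyloxy)buta-1,3-diene
Conditions: Me3SiCl, Et3N, ZnCl2 (cat.), toluene, 40 °C; filtration under Ar, distillation
Reagents that add atoms: chlorotrimethylsilane, C[Si](C)(C)Cl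
Why: Silyl enol ether formation at the only enolisable position (the acetyl methyl group) gives the electron-rich diene, which is handled with exclusion of moisture and used freshly distilled.

Step 4
Reactants: 7 (9Z)-octadec-9-enedioic acid
Product: 8 (9Z)-octadec-9-ene-1,18-diol
Conditions: LiAlH4 (excess), THF, 0 °C to reflux; H2O, aq. NaOH work-up
Reagents that add atoms: none
Why: Hydride reduction of both carboxylic acids to primary alcohols; LiAlH4 does not touch an isolated alkene, whereas a borane would hydroborate it.

Step 5
Reactants: 8 (9Z)-octadec-9-ene-1,18-diol
Product: 9 (9Z)-octadec-9-enedial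
Conditions: 2,2,6,6-tetramethylpiperidin-1-oxyl (TEMPO, 10 mol %), PhI(OAc)2 (2.4 equiv), CH2Cl2, rt
Reagents that add atoms: none
Why: Oxoammonium-mediated oxidation of primary alcohols stops at the aldehyde in the absence of water and leaves the cis alkene alone; the dialdehyde is used without delay.

Step 6
Reactants: 9 (9Z)-octadec-9-enedial; 10 dimethyl (1-diazo-2-oxopropyl)phosphonate
Product: 11 (10Z)-icos-10-ene-1,19-diyne
Conditions: 10 (2.6 equiv), K2CO3, MeOH, 0 °C to rt
Reagents that add atoms: dimethyl (1-diazo-2-oxopropyl)phosphonate (10, also listed as reactant), COP(=O)(OC)C(=[N+]=[N-])C(C)=O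
Why: Ohira–Bestmann homologation: methanolysis of 10 frees the diazomethylphosphonate anion, which olefinates each aldehyde; loss of N2 and 1,2-hydride shift of the alkylidene carbene give the terminal alkynes under conditions mild enough for an enolisable aldehyde.

Step 7
Reactants: 11 (10Z)-icos-10-ene-1,19-diyne
Product: 13 dimethyl (11Z)-docos-11-ene-2,20-diynedioate, via dilithium bis(acetylide) 12 (not isolated)
Conditions: n-BuLi (2.2 equiv), THF, −78 °C; ClCO2Me (3 equiv), −78 to 0 °C
Reagents that add atoms: methyl chloroformate, COC(=O)Cl
Why: Deprotonation of both terminal alkynes and C-acylation of the lithium acetylides with a chloroformate is the standard route to alk-2-ynoates; nothing else in 11 is acidic or electrophilic.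

Step 8
Reactants: 13 dimethyl (11Z)-docos-11-ene-2,20-diynedioate; 6 1,1-dimethoxy-3-(trimethylsilyloxy)buta-1,3-diene
Product: 16 dimethyl 6,6'-[(8Z)-hexadec-8-ene-1,16-diyl]bis(4-hydroxy-2-methoxybenzoate), via twofold cyclohexa-1,4-diene cycloadduct 14 (not isolated), via bis(aryl trimethylsilyl ether) 15 (not isolated)
Conditions: 6 (6 equiv), toluene (minimal), sealed tube, 130 °C; then 1 M HCl, THF, rt
Reagents that add atoms: none
Why: Twofold intermolecular Diels–Alder benzannulation; the closest known reaction type is the cycloaddition of 1,1-dialkoxy-3-silyloxybutadienes to β-alkyl alk-2-ynoates with aromatisation by loss of alcohol. The largest HOMO coefficient of 6 lies at its CH2 terminus and the largest LUMO coefficient of each ynoate at the chain-bearing β-carbon, so the concerted but asynchronous [4+2] event joins CH2 to Cβ and the ketene-acetal carbon to the ester-bearing Cα. Each ring is closed by this intermolecular cycloaddition, both ring bonds forming in one step (not by an exo or endo cyclisation), to give the cyclohexa-1,4-diene 14. 14 aromatises by 1,4-elimination of methanol (one ketal methoxy group and a ring CH2 hydrogen) to 15, and the acidic work-up cleaves the O–Si bonds to 16; any adduct that hydrolyses before eliminating is already at the arene oxidation level and ends up as 16 as well. No stereocentre is formed, since the sp3 carbons of 14 are not stereogenic, and the cis alkene is not involved. The step needs regioselectivity (chain meta to both oxygens), secured by the matched polarisation of the ketene-acetal diene and the ester-activated alkyne. It also needs chemoselectivity for the ynoates over the alkene, secured because the electron-rich diene has no affinity for an unactivated alkene. The two ynoates are sixteen carbon atoms apart and react independently, so an excess of 6 should carry both to completion.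

Step 9
Reactants: 16 dimethyl 6,6'-[(8Z)-hexadec-8-ene-1,16-diyl]bis(4-hydroxy-2-methoxybenzoate)
Product: 17 dimethyl 6,6'-[(8Z)-hexadec-8-ene-1,16-diyl]bis(2,4-dihydroxybenzoate)
Conditions: BCl3 (6 equiv), CH2Cl2, −78 to 0 °C; aq. NaHCO3
Reagents that add atoms: none
Why: Chelation-controlled Lewis-acid ether cleavage: BCl3 bridges the ester carbonyl and the ortho methoxy oxygen and chloride removes only that methyl group. The para phenol is merely borylated and freed on work-up, and the methyl ester and the alkene are inert at low temperature.

Step 10
Reactants: 17 dimethyl 6,6'-[(8Z)-hexadec-8-ene-1,16-diyl]bis(2,4-dihydroxybenzoate)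
Product: 19 5,5'-[(8Z)-hexadec-8-ene-1,16-diyl]di(benzene-1,3-diol), via bis(2,4-dihydroxybenzoic acid) 18 (not isolated)
Conditions: KOH (aq., excess), 1,4-dioxane, reflux, Ar (degassed); then aq. HCl to pH 2, 70 °C
Reagents that add atoms: none
Why: Saponification gives the β-resorcylic acids 18, which lose CO2 on warming in acid by ipso-protonation of the ring carbon ortho and para to the two hydroxyl groups (a vinylogous β-keto acid); this is the classical ester hydrolysis–protodecarboxylation route to 5-alkylresorcinols.

Step 11
Reactants: 19 5,5'-[(8Z)-hexadec-8-ene-1,16-diyl]di(benzene-1,3-diol)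
Product: 20 3-[(8Z)-16-(3,5-dihydroxyphenyl)hexadec-8-en-1-yl]-5-hydroxyphenyl acetate (oncostemonol B)
Conditions: Ac2O (0.7 equiv, slow addition), pyridine, THF, 0 °C; chromatography, recovered 19 recycled
Reagents that add atoms: acetic anhydride, CC(=O)OC(C)=O
Why: Acylation of a phenol by an anhydride under amine base; the four hydroxyl groups are equivalent, so a sub-stoichiometric charge should make the mono-acetate the main converted product. Unchanged 19 is recovered, and over-acetylated material can be methanolysed back to 19.

## Compound list

1 | acetyl chloride | CC(Cl)=O | starting material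
2 | 1,1-dichloroethene | C=C(Cl)Cl | starting material
3 | 4,4,4-trichlorobutan-2-one | CC(=O)CC(Cl)(Cl)Cl | intermediate (not isolated)
4 | 4,4-dichlorobut-3-en-2-one | CC(=O)C=C(Cl)Cl | intermediate
5 | 4,4-dimethoxybut-3-en-2-one | CC(=O)C=C(OC)OC | intermediate
6 | 1,1-dimethoxy-3-(trimethylsilyloxy)buta-1,3-diene | COC(OC)=CC(=C)O[Si](C)(C)C | intermediate
7 | (9Z)-octadec-9-enedioic acid | OC(=O)CCCCCCC/C=C\CCCCCCCC(=O)O | starting material
8 | (9Z)-octadec-9-ene-1,18-diol | OCCCCCCCC/C=C\CCCCCCCCO | intermediate
9 | (9Z)-octadec-9-enedial | O=CCCCCCCC/C=C\CCCCCCCC=O | intermediate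
10 | dimethyl (1-diazo-2-oxopropyl)phosphonate | COP(=O)(OC)C(=[N+]=[N-])C(C)=O | starting material
11 | (10Z)-icos-10-ene-1,19-diyne | C#CCCCCCCC/C=C\CCCCCCCC#C | intermediate
12 | dilithium (10Z)-icos-10-ene-1,19-diyne-1,20-diide | [Li]C#CCCCCCCC/C=C\CCCCCCCC#C[Li] | intermediate (not isolated)
13 | dimethyl (11Z)-docos-11-ene-2,20-diynedioate | COC(=O)C#CCCCCCCC/C=C\CCCCCCCC#CC(=O)OC | intermediate
14 | dimethyl 2,2'-[(8Z)-hexadec-8-ene-1,16-diyl]bis[6,6-dimethoxy-4-(trimethylsilyloxy)cyclohexa-1,4-diene-1-carboxylate] | COC(=O)C1=C(CCCCCCC/C=C\CCCCCCCC2=C(C(=O)OC)C(OC)(OC)C=C(O[Si](C)(C)C)C2)CC(O[Si](C)(C)C)=CC1(OC)OC | intermediate (not isolated)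
15 | dimethyl 6,6'-[(8Z)-hexadec-8-ene-1,16-diyl]bis[2-methoxy-4-(trimethylsilyloxy)benzoate] | COC(=O)c1c(OC)cc(O[Si](C)(C)C)cc1CCCCCCC/C=C\CCCCCCCc1cc(O[Si](C)(C)C)cc(OC)c1C(=O)OC | intermediate (not isolated)
16 | dimethyl 6,6'-[(8Z)-hexadec-8-ene-1,16-diyl]bis(4-hydroxy-2-methoxybenzoate) | COC(=O)c1c(OC)cc(O)cc1CCCCCCC/C=C\CCCCCCCc1cc(O)cc(OC)c1C(=O)OC | intermediate
17 | dimethyl 6,6'-[(8Z)-hexadec-8-ene-1,16-diyl]bis(2,4-dihydroxybenzoate) | COC(=O)c1c(O)cc(O)cc1CCCCCCC/C=C\CCCCCCCc1cc(O)cc(O)c1C(=O)OC | intermediate
18 | 6,6'-[(8Z)-hexadec-8-ene-1,16-diyl]bis(2,4-dihydroxybenzoic acid) | OC(=O)c1c(O)cc(O)cc1CCCCCCC/C=C\CCCCCCCc1cc(O)cc(O)c1C(=O)O | intermediate (not isolated)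
19 | 5,5'-[(8Z)-hexadec-8-ene-1,16-diyl]di(benzene-1,3-diol) | Oc1cc(O)cc(CCCCCCC/C=C\CCCCCCCc2cc(O)cc(O)c2)c1 | intermediate
20 | 3-[(8Z)-16-(3,5-dihydroxyphenyl)hexadec-8-en-1-yl]-5-hydroxyphenyl acetate (oncostemonol B) | CC(=O)Oc1cc(O)cc(CCCCCCC/C=C\CCCCCCCc2cc(O)cc(O)c2)c1 | target

## Step count and risks

Total step count: 11 (steps 1–3 for the diene, steps 4–7 for the bis(ynoate), steps 8–11 in common). Longest linear sequence: 8 steps (steps 4–11, from 7).

**Step 8 (key step).** The β-alkyl, singly activated alkynes are slow dienophiles. Thermal decomposition or adventitious hydrolysis of the diene may outrun cycloaddition, leaving one or both chain ends unreacted.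
Fallback: an anionic ring construction on the same bis(ynoate), setting out from 13 and returning at 19.
- 13 is treated with the sodium enolate of dimethyl 3-oxopentanedioate (NaH, THF, rt to reflux). Conjugate addition to each ynoate is followed by Claisen ring closure onto the ynoate ester and enolisation, giving tetramethyl 6,6'-[(8Z)-hexadec-8-ene-1,16-diyl]bis(2,4-dihydroxybenzene-1,3-dicarboxylate) F1.
- Alkaline hydrolysis of F1 (aq. KOH, reflux, Ar) gives the tetra-acid 6,6'-[(8Z)-hexadec-8-ene-1,16-diyl]bis(2,4-dihydroxybenzene-1,3-dicarboxylic acid) F2, which decarboxylates four times on acidification and warming to 19.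
- This Michael–Claisen benzannulation of alkynoates is known chemistry and bypasses steps 8 to 10.

**Step 11.** Acylation does not stop cleanly at one of four equivalent hydroxyl groups. Over-acetylation and a statistical product distribution limit the amount of 20 per pass, and the polar phenols must be separated by degree of acetylation.
Fallback: approach the mono-acetate from the other side, setting out from 19 and returning at 20.
- Exhaustive acetylation (Ac2O, pyridine) gives the air-stable, easily purified tetraacetate (8Z)-hexadec-8-ene-1,16-diyldi(benzene-5,1,3-triyl) tetraacetate F3.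
- Partial methanolysis (K2CO3 cat., MeOH/THF, 0 °C, monitored) should then remove acetyl groups one at a time. Once a ring has lost one acetyl group, its phenoxide should retard loss of the second, so the mixture should pass through the species with one acetate per ring. The problem is thereby reduced from four sites to two before 20 is reached.

**Step 10.** Acyl substitution at the ester is slow because it is flanked by two ortho substituents and deactivated by the phenoxides. Prolonged heating in alkali invites air oxidation of the electron-rich rings.
Fallback: cleave the ester at the alkyl–oxygen bond instead of the acyl–oxygen bond, setting out from 17 and returning at 19. LiI in refluxing pyridine dealkylates the methyl esters by SN2 attack at the unhindered methyl carbon, giving 18 as its lithium salt. Acidification and warming then decarboxylate it to 19. No new compound is involved.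

**Step 9.** Ether cleavage may be incomplete at one of the two rings. Hydrogen chloride generated in the mixture may also add to the alkene or promote cis/trans isomerisation if the mixture warms.
Fallback: avoid the methyl ether altogether by changing the diene, setting out from 13 and returning at 17.
- 5,5-Dimethyl-1,3-bis(trimethylsilyloxy)cyclohexa-1,3-diene F4 is prepared from 5,5-dimethylcyclohexane-1,3-dione (Me3SiOTf, Et3N).
- F4 is heated with 13 (neat, 140–160 °C). The bicyclic adduct dimethyl 3,3'-[(8Z)-hexadec-8-ene-1,16-diyl]bis[8,8-dimethyl-1,5-bis(trimethylsilyloxy)bicyclo[2.2.2]octa-2,5-diene-2-carboxylate] F5 loses 2-methylpropene by retro-Diels–Alder reaction.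
- This gives dimethyl 6,6'-[(8Z)-hexadec-8-ene-1,16-diyl]bis[2,4-bis(trimethylsilyloxy)benzoate] F6, whose silyl ethers are hydrolysed on mild acidic work-up to 17.
- The same ring bonds form, and both phenols arrive free.

## Further compounds

F1 | step 8 | tetramethyl 6,6'-[(8Z)-hexadec-8-ene-1,16-diyl]bis(2,4-dihydroxybenzene-1,3-dicarboxylate) | COC(=O)c1c(O)c(C(=O)OC)c(O)cc1CCCCCCC/C=C\CCCCCCCc1cc(O)c(C(=O)OC)c(O)c1C(=O)OC
F2 | step 8 | 6,6'-[(8Z)-hexadec-8-ene-1,16-diyl]bis(2,4-dihydroxybenzene-1,3-dicarboxylic acid) | OC(=O)c1c(O)c(C(=O)O)c(O)cc1CCCCCCC/C=C\CCCCCCCc1cc(O)c(C(=O)O)c(O)c1C(=O)O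
F3 | step 11 | (8Z)-hexadec-8-ene-1,16-diyldi(benzene-5,1,3-triyl) tetraacetate | CC(=O)Oc1cc(OC(C)=O)cc(CCCCCCC/C=C\CCCCCCCc2cc(OC(C)=O)cc(OC(C)=O)c2)c1
F0 | step 10 | none | none
F4 | step 9 | 5,5-dimethyl-1,3-bis(trimethylsilyloxy)cyclohexa-1,3-diene | CC1(C)CC(O[Si](C)(C)C)=CC(O[Si](C)(C)C)=C1
F5 | step 9 | dimethyl 3,3'-[(8Z)-hexadec-8-ene-1,16-diyl]bis[8,8-dimethyl-1,5-bis(trimethylsilyloxy)bicyclo[2.2.2]octa-2,5-diene-2-carboxylate] (mixture of bridgehead stereoisomers) | COC(=O)C1=C(CCCCCCC/C=C\CCCCCCCC2=C(C(=O)OC)C3(O[Si](C)(C)C)C=C(O[Si](C)(C)C)C2C(C)(C)C3)C2C(O[Si](C)(C)C)=CC1(O[Si](C)(C)C)CC2(C)C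
F6 | step 9 | dimethyl 6,6'-[(8Z)-hexadec-8-ene-1,16-diyl]bis[2,4-bis(trimethylsilyloxy)benzoate] | COC(=O)c1c(O[Si](C)(C)C)cc(O[Si](C)(C)C)cc1CCCCCCC/C=C\CCCCCCCc1cc(O[Si](C)(C)C)cc(O[Si](C)(C)C)c1C(=O)OC
A1 | alternative 1 | bis(1,3-dioxoisoindolin-2-yl) (9Z)-octadec-9-enedioate | O=C(CCCCCCC/C=C\CCCCCCCC(=O)ON1C(=O)c2ccccc2C1=O)ON1C(=O)c2ccccc2C1=O
A2 | alternative 1 | [3,5-bis(tert-butyldimethylsilyloxy)phenyl]zinc chloride | CC(C)(C)[Si](C)(C)Oc1cc([Zn]Cl)cc(O[Si](C)(C)C(C)(C)C)c1
A3 | alternative 1 | (8Z)-1,16-bis[3,5-bis(tert-butyldimethylsilyloxy)phenyl]hexadec-8-ene | CC(C)(C)[Si](C)(C)Oc1cc(CCCCCCC/C=C\CCCCCCCc2cc(O[Si](C)(C)C(C)(C)C)cc(O[Si](C)(C)C(C)(C)C)c2)cc(O[Si](C)(C)C(C)(C)C)c1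
A4 | alternative 2 | (3E,12Z,21E)-tetracosa-3,12,21-triene-2,23-dione | CC(=O)/C=C/CCCCCCC/C=C\CCCCCCC/C=C/C(C)=O
A5 | alternative 2 | dimethyl (11Z)-3,20-bis(2-oxopropyl)docos-11-enedioate | COC(=O)CC(CC(C)=O)CCCCCCC/C=C\CCCCCCCC(CC(C)=O)CC(=O)OC
A6 | alternative 2 | 5,5'-[(8Z)-hexadec-8-ene-1,16-diyl]bis(cyclohexane-1,3-dione) | O=C1CC(=O)CC(C1)CCCCCCC/C=C\CCCCCCCC1CC(=O)CC(=O)C1
A7 | alternative 3 | methyl 3,5-dioxohexanoate | COC(=O)CC(=O)CC(C)=O
A8 | alternative 3 | dimethyl (15Z)-3,5,7,24,26,28-hexaoxotriacont-15-enedioate | COC(=O)CC(=O)CC(=O)CC(=O)CCCCCCC/C=C\CCCCCCCC(=O)CC(=O)CC(=O)CC(=O)OC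
A9 | alternative 3 | dimethyl 6,6'-[(8Z)-hexadec-8-ene-1,16-diyl]bis(2,4-dihydroxybenzoate) | COC(=O)c1c(O)cc(O)cc1CCCCCCC/C=C\CCCCCCCc1cc(O)cc(O)c1C(=O)OC
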